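## Retrosynthetic overview

1. Ring labels: ring A is the furan ring of the benzofuran, ring B the central dihydrofuran ring, ring C the outer dihydrofuran ring. The target comes from its nonamethyl ether with ring C still 2,3-cis; the last step is global O-demethylation with C2 epimerisation of ring C.
2. The nonamethyl ether comes from a stilbene that carries a 2-hydroxyaryl ketone at one end and a latent o-quinone methide at the other, plus two equivalents of one 4-methoxybenzyl sulfur ylide. A double formal [4+1] annulation closes rings A and B in one operation, and ring C relays its configuration to C3 of ring B.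
3. That stilbene comes from the aryllithium of a 4-bromo ring C building block and a stilbene aldehyde whose O-Boc group migrates to the new carbinol.
4. The ring C bromide comes from an enantioselective dirhodium-carbene C–H insertion of a diaryldiazomethane, the only catalytic asymmetric step. The stilbene aldehyde comes from a Heck coupling. Both ketone arms derive from one Friedel–Crafts ketone.
5. Ring order: C first, then A and B together.

Assumption: Rh2(S-PTAD)4 is taken as the catalyst enantiomer that gives the (2R,3S) ring C in step 4; if a trial shows the opposite sense, Rh2(R-PTAD)4 is used with no other change.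

## Route

Step 1
Reactants: 1 1-bromo-3,5-dimethoxybenzene; 2 3,5-dimethoxybenzoyl chloride
Product: 4 (2-bromo-6-hydroxy-4-methoxyphenyl)(3,5-dimethoxyphenyl)methanone, via dimethoxy ketone 3 (not isolated)
Conditions: AlCl3 (3 equiv), CH2Cl2, 0 → 40 °C; H2O work-up
Reagents that add atoms: none
Why: Friedel–Crafts acylation occurs at C2 of 1 (ortho and para to the two methoxy groups, less hindered than the position between them), and AlCl3 chelated between the new carbonyl and the ortho methoxy group then cleaves only that ether (chelation-assisted demethylation).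

Step 2
Reactants: 4 (2-bromo-6-hydroxy-4-methoxyphenyl)(3,5-dimethoxyphenyl)methanone; 5 4-methoxybenzyl chloride
Product: 6 {2-bromo-4-methoxy-6-[(4-methoxybenzyl)oxy]phenyl}(3,5-dimethoxyphenyl)methanone
Conditions: K2CO3, DMF, 60 °C
Reagents that add atoms: none
Why: Williamson ether synthesis on the phenoxide installs the benzylic CH2 that later becomes C2 of ring C.

Step 3
Reactants: 6 {2-bromo-4-methoxy-6-[(4-methoxybenzyl)oxy]phenyl}(3,5-dimethoxyphenyl)methanone
Product: 7 hydrazone of ketone 6 (E/Z mixture)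
Conditions: N2H4·H2O (20 equiv), AcOH (cat.), n-BuOH, 120 °C, sealed tube
Reagents that add atoms: hydrazine (used as the hydrate), NN
Why: Acid-catalysed hydrazone condensation, with a large excess of hydrazine and heat to overcome the di-ortho-substituted ketone and suppress azine formation.

Step 4
Reactants: 7 hydrazone of ketone 6
Product: 9 (2R,3S)-4-bromo-3-(3,5-dimethoxyphenyl)-6-methoxy-2-(4-methoxyphenyl)-2,3-dihydro-1-benzofuran (2,3-cis), via diazoalkane 8 (not isolated)
Conditions: MnO2 (8 equiv), MeCN, 0 °C; then Rh2(S-PTAD)4 (1 mol %), 0 → 23 °C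
Reagents that add atoms: none
Why: MnO2 dehydrogenates the hydrazone to the diaryldiazomethane, and the donor/donor dirhodium carbene inserts into one enantiotopic benzylic C–H bond of the ether (enantioselective intramolecular 1,5 C–H insertion); the chiral carboxylate catalyst selects the C–H bond and the concerted insertion gives the 2,3-cis ring with 3S configuration.

Step 5
Reactants: 4 (2-bromo-6-hydroxy-4-methoxyphenyl)(3,5-dimethoxyphenyl)methanone
Product: 10 (2-ethenyl-6-hydroxy-4-methoxyphenyl)(3,5-dimethoxyphenyl)methanone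
Conditions: vinylboronic acid pinacol ester (1.5 equiv), Pd(PPh3)4 (5 mol %), K2CO3, dioxane/H2O, 90 °C
Reagents that add atoms: vinylboronic acid pinacol ester (2-ethenyl-4,4,5,5-tetramethyl-1,3,2-dioxaborolane), C=CB1OC(C)(C)C(C)(C)O1
Why: Suzuki–Miyaura coupling of the aryl bromide, which tolerates the hydrogen-bonded phenol and the diaryl ketone.

Step 6
Reactants: 11 2-hydroxy-5-iodobenzaldehyde
Product: 12 tert-butyl 2-formyl-4-iodophenyl carbonate
Conditions: Boc2O (1.1 equiv), DMAP (5 mol %), CH2Cl2, 0 → 23 °C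
Reagents that add atoms: di-tert-butyl dicarbonate, CC(C)(C)OC(=O)OC(=O)OC(C)(C)C
Why: DMAP-catalysed O-acylation puts on the carbonate that will later migrate to the benzylic oxygen and act as the leaving group of the o-quinone methide.

Step 7
Reactants: 10 (2-ethenyl-6-hydroxy-4-methoxyphenyl)(3,5-dimethoxyphenyl)methanone; 12 tert-butyl 2-formyl-4-iodophenyl carbonate
Product: 13 tert-butyl 4-{(E)-2-[2-(3,5-dimethoxybenzoyl)-3-hydroxy-5-methoxyphenyl]ethenyl}-2-formylphenyl carbonate
Conditions: Pd(OAc)2 (5 mol %), n-Bu4NCl, NaHCO3, DMF, 70 °C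
Reagents that add atoms: none
Why: Heck reaction under ligand-free conditions: syn-carbopalladation of the styrene and syn-β-hydride elimination give the E-stilbene, and the mild hydrogen carbonate base leaves the aryl carbonate and aldehyde untouched.

Step 8
Reactants: 9 (2R,3S)-4-bromo-3-(3,5-dimethoxyphenyl)-6-methoxy-2-(4-methoxyphenyl)-2,3-dihydro-1-benzofuran; 13 tert-butyl 4-{(E)-2-[2-(3,5-dimethoxybenzoyl)-3-hydroxy-5-methoxyphenyl]ethenyl}-2-formylphenyl carbonate
Product: 16 benzhydryl tert-butyl carbonate with free phenols and ring C cis-(2R,3S) (both carbinol epimers; full name in the list), via aryllithium 14 (not isolated), via alkoxide 15 (not isolated)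
Conditions: 9 (1.2 equiv), n-BuLi, THF, −78 °C; then 13 pre-treated with NaH (1.0 equiv, THF, 0 °C), −78 °C; AcOH, −78 °C
Reagents that add atoms: none
Why: Bromine–lithium exchange gives aryllithium 14, which adds to the aldehyde (the hindered ketone is shielded as its chelated phenoxide), and the new alkoxide takes over the neighbouring tert-butoxycarbonyl group (anionic O-to-O carbonate shift known from o-quinone methide chemistry); cold protonation leaves the phenol and benzylic carbonate of a latent o-quinone methide, and the carbinol centre, formed as a mixture, is erased in step 10.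

Step 9
Reactants: 5 4-methoxybenzyl chloride
Product: 17 1-(4-methoxybenzyl)thiolan-1-ium tetrafluoroborate
Conditions: tetrahydrothiophene (3 equiv), NaBF4 (1.5 equiv), MeCN, 23 °C
Reagents that add atoms: tetrahydrothiophene, C1CCSC1; sodium tetrafluoroborate, [Na+].F[B-](F)(F)F
Why: S-alkylation of the sulfide by the activated benzylic chloride with anion metathesis gives a non-nucleophilic sulfonium salt as the ylide precursor.

Step 10
Reactants: 16 benzhydryl tert-butyl carbonate with free phenols and ring C cis-(2R,3S); 17 1-(4-methoxybenzyl)thiolan-1-ium tetrafluoroborate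
Product: 20 nonamethyl ether of the target with ring B trans-(2R,3R) and ring C cis-(2R,3S), via quinone methide 18 (not isolated), via tertiary alcohol 19 (not isolated)
Conditions: 17 (3.0 equiv), LiN(SiMe3)2 (3.0 equiv), THF, −78 °C; then 16 pre-treated with LiN(SiMe3)2 (2.1 equiv), −78 → 23 °C; then AcOH, TsOH·H2O (10 mol %), 23 °C
Reagents that add atoms: none
Why: Proposed new method: one ylide performs two formal [4+1] annulations in one pot — the phenoxide of 16 expels tert-butyl carbonate to give o-quinone methide 18, the benzylic sulfur ylide adds to its methide carbon and the phenoxide displaces thiolane (5-exo-tet) to close ring B, while a second ylide adds to the lithium-chelated 2-hydroxyaryl ketone and that phenoxide likewise displaces thiolane to give tertiary alcohol 19, which loses water under acid to aromatise ring A; C3 of ring B is set by substrate control (the quinone methide ring sits anti to the C3 aryl group of ring C across the twisted aryl–methide bond and the ylide enters from the open C5–H flank, giving 3R), C2 closes trans and any cis isomer is levelled in step 11; the closest known reaction types are the sulfur-ylide [4+1] annulation of o-quinone methides to trans-2,3-dihydrobenzofurans and the Corey–Chaykovsky-type annulation of 2-hydroxyaryl ketones to 3-hydroxy-2,3-dihydrobenzofurans and benzofurans.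

Step 11
Reactants: 20 nonamethyl ether of the target with ring B trans-(2R,3R) and ring C cis-(2R,3S)
Product: 21 target CNP0135983.1
Conditions: BBr3 (20 equiv), CH2Cl2, −78 → 23 °C; H2O work-up
Reagents that add atoms: none
Why: BBr3 cleaves all nine aryl methyl ethers (Lewis acid ether cleavage) and reversibly ionises the C2–O bond of ring C to a benzylic cation stabilised by the para-oxygenated aryl group, so the cis ring recloses to the more stable trans-(2S,3S) ring with C3 untouched, while ring B stays trans-(2R,3R).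

## Compound list

1 | 1-bromo-3,5-dimethoxybenzene | COc1cc(OC)cc(Br)c1 | starting material
2 | 3,5-dimethoxybenzoyl chloride | COc1cc(OC)cc(C(=O)Cl)c1 | starting material
3 | (2-bromo-4,6-dimethoxyphenyl)(3,5-dimethoxyphenyl)methanone | COc1cc(OC)c(C(=O)c2cc(OC)cc(OC)c2)c(Br)c1 | intermediate
4 | (2-bromo-6-hydroxy-4-methoxyphenyl)(3,5-dimethoxyphenyl)methanone | COc1cc(O)c(C(=O)c2cc(OC)cc(OC)c2)c(Br)c1 | intermediate
5 | 4-methoxybenzyl chloride | COc1ccc(CCl)cc1 | starting material
6 | {2-bromo-4-methoxy-6-[(4-methoxybenzyl)oxy]phenyl}(3,5-dimethoxyphenyl)methanone | COc1ccc(COc2cc(OC)cc(Br)c2C(=O)c2cc(OC)cc(OC)c2)cc1 | intermediate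
7 | hydrazone of 6 (E/Z mixture) | COc1ccc(COc2cc(OC)cc(Br)c2C(=NN)c2cc(OC)cc(OC)c2)cc1 | intermediate
8 | 1-bromo-2-[diazo(3,5-dimethoxyphenyl)methyl]-5-methoxy-3-[(4-methoxybenzyl)oxy]benzene | COc1ccc(COc2cc(OC)cc(Br)c2C(=[N+]=[N-])c2cc(OC)cc(OC)c2)cc1 | intermediate
9 | (2R,3S)-4-bromo-3-(3,5-dimethoxyphenyl)-6-methoxy-2-(4-methoxyphenyl)-2,3-dihydro-1-benzofuran (cis) | Brc1cc(OC)cc2c1[C@H](c1cc(OC)cc(OC)c1)[C@H](c1ccc(OC)cc1)O2 | intermediate
10 | (2-ethenyl-6-hydroxy-4-methoxyphenyl)(3,5-dimethoxyphenyl)methanone | COc1cc(O)c(C(=O)c2cc(OC)cc(OC)c2)c(C=C)c1 | intermediate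
11 | 2-hydroxy-5-iodobenzaldehyde | O=Cc1cc(I)ccc1O | starting material
12 | tert-butyl 2-formyl-4-iodophenyl carbonate | CC(C)(C)OC(=O)Oc1ccc(I)cc1C=O | intermediate
13 | tert-butyl 4-{(E)-2-[2-(3,5-dimethoxybenzoyl)-3-hydroxy-5-methoxyphenyl]ethenyl}-2-formylphenyl carbonate | COc1cc(O)c(C(=O)c2cc(OC)cc(OC)c2)c(/C=C/c2ccc(OC(=O)OC(C)(C)C)c(C=O)c2)c1 | intermediate
14 | [(2R,3S)-3-(3,5-dimethoxyphenyl)-6-methoxy-2-(4-methoxyphenyl)-2,3-dihydro-1-benzofuran-4-yl]lithium | [Li]c1cc(OC)cc2c1[C@H](c1cc(OC)cc(OC)c1)[C@H](c1ccc(OC)cc1)O2 | intermediate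
15 | lithium alkoxide from addition of 14 to the aldehyde of 13 (sodium phenoxide on the ketone arm, carbonate still on the aryl oxygen, carbinol epimers) | COc1cc([O-])c(C(=O)c2cc(OC)cc(OC)c2)c(/C=C/c2ccc(OC(=O)OC(C)(C)C)c(C([O-])c3cc(OC)cc4c3[C@H](c3cc(OC)cc(OC)c3)[C@H](c3ccc(OC)cc3)O4)c2)c1.[Li+].[Na+] | intermediate
16 | tert-butyl [(2R,3S)-3-(3,5-dimethoxyphenyl)-6-methoxy-2-(4-methoxyphenyl)-2,3-dihydro-1-benzofuran-4-yl]{5-[(E)-2-[2-(3,5-dimethoxybenzoyl)-3-hydroxy-5-methoxyphenyl]ethenyl]-2-hydroxyphenyl}methyl carbonate (both carbinol epimers) | CC(C)(C)OC(=O)OC(c1cc(/C=C/c2cc(OC)cc(O)c2C(=O)c2cc(OC)cc(OC)c2)ccc1O)c1cc(OC)cc2c1[C@H](c1cc(OC)cc(OC)c1)[C@H](c1ccc(OC)cc1)O2 | intermediate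
17 | 1-(4-methoxybenzyl)thiolan-1-ium tetrafluoroborate | COc1ccc(C[S+]2CCCC2)cc1.F[B-](F)(F)F | intermediate
18 | o-quinone methide from 16: 6-{[(2R,3S)-ring C-4-yl]methylidene}-4-{(E)-2-[2-(3,5-dimethoxybenzoyl)-3-hydroxy-5-methoxyphenyl]ethenyl}cyclohexa-2,4-dien-1-one (drawn with the remote phenol protonated) | COc1cc(O)c(C(=O)c2cc(OC)cc(OC)c2)c(/C=C/C2=CC(=Cc3cc(OC)cc4c3[C@H](c3cc(OC)cc(OC)c3)[C@H](c3ccc(OC)cc3)O4)C(=O)C=C2)c1 | intermediate
19 | doubly annulated tertiary alcohol: as 20 but with ring A as a 3-hydroxy-2,3-dihydrofuran (ring A centres as a mixture) | COc1ccc(C2Oc3cc(OC)cc(/C=C/c4ccc5c(c4)[C@@H](c4cc(OC)cc6c4[C@H](c4cc(OC)cc(OC)c4)[C@H](c4ccc(OC)cc4)O6)[C@H](c4ccc(OC)cc4)O5)c3C2(O)c2cc(OC)cc(OC)c2)cc1 | intermediate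
20 | (2R,3R)-3-[(2R,3S)-3-(3,5-dimethoxyphenyl)-6-methoxy-2-(4-methoxyphenyl)-2,3-dihydro-1-benzofuran-4-yl]-5-{(E)-2-[3-(3,5-dimethoxyphenyl)-6-methoxy-2-(4-methoxyphenyl)-1-benzofuran-4-yl]ethenyl}-2-(4-methoxyphenyl)-2,3-dihydro-1-benzofuran | COc1ccc(-c2oc3cc(OC)cc(/C=C/c4ccc5c(c4)[C@@H](c4cc(OC)cc6c4[C@H](c4cc(OC)cc(OC)c4)[C@H](c4ccc(OC)cc4)O6)[C@H](c4ccc(OC)cc4)O5)c3c2-c2cc(OC)cc(OC)c2)cc1 | intermediate
21 | 5-[(2S,3S)-4-[(2R,3R)-5-{(E)-2-[3-(3,5-dihydroxyphenyl)-6-hydroxy-2-(4-hydroxyphenyl)-1-benzofuran-4-yl]ethenyl}-2-(4-hydroxyphenyl)-2,3-dihydro-1-benzofuran-3-yl]-6-hydroxy-2-(4-hydroxyphenyl)-2,3-dihydro-1-benzofuran-3-yl]benzene-1,3-diol | Oc1ccc(-c2oc3cc(O)cc(/C=C/c4ccc5c(c4)[C@@H](c4cc(O)cc6c4[C@H](c4cc(O)cc(O)c4)[C@@H](c4ccc(O)cc4)O6)[C@H](c4ccc(O)cc4)O5)c3c2-c2cc(O)cc(O)c2)cc1 | target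

## Step count and risks

Total: 11 steps. Longest linear sequence: 7 steps (steps 1, 2, 3, 4, 8, 10, 11).

The three steps most likely to fail:

Step 10 (double annulation). The hindered, phenoxide-deactivated ketone may not take up the semi-stabilised ylide even though the quinone methide end reacts. The fallback sets out from 16 and returns at 20. Only 1.2 equiv of the ylide from 17 is used at −78 → 0 °C, so that only the quinone methide annulation occurs; this gives the ring B-closed hydroxy ketone F1. Its phenol is acylated with 4-methoxybenzoyl chloride (Et3N, DMAP, CH2Cl2) to the keto 4-methoxybenzoate F2. Low-valent titanium (TiCl3, Zn(Cu), DME, reflux) then couples the ketone and ester carbonyls reductively into the C2=C3 bond of ring A, which gives 20.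

Step 3 (hydrazone of a di-ortho-substituted benzophenone). The twisted ketone may resist condensation. The fallback sets out from 4 and returns at 7. Hydrazine is condensed first with the hydrogen-bonded hydroxy ketone 4, whose hydroxyaryl ring lies in the carbonyl plane and leaves both faces open, to give the hydroxy hydrazone F3. The phenoxide of F3 is then alkylated with 5 (K2CO3, DMF, 23 °C), which gives 7.

Step 11 (ninefold demethylation with epimerisation). Prolonged Lewis acid exposure can open ring B to a cation that is trapped by a neighbouring resorcinol ring (Friedel–Crafts), before ring C has fully epimerised. The fallback sets out from 20 and returns at 21. The BBr3 cleavage is run cold and short (−78 → 0 °C) so that ring C survives as the cis isomer, giving the ring C-cis nonaphenol F4. C2 of ring C is then epimerised without acid by K2CO3 in MeOH at 40 °C (phenoxide-driven opening to a p-quinone methide and reclosure to the trans ring), which gives 21.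

Further compounds

F1 | step 10 | (2-{(E)-2-[(2R,3R)-3-[(2R,3S)-3-(3,5-dimethoxyphenyl)-6-methoxy-2-(4-methoxyphenyl)-2,3-dihydro-1-benzofuran-4-yl]-2-(4-methoxyphenyl)-2,3-dihydro-1-benzofuran-5-yl]ethenyl}-6-hydroxy-4-methoxyphenyl)(3,5-dimethoxyphenyl)methanone | COc1cc(O)c(C(=O)c2cc(OC)cc(OC)c2)c(/C=C/c2ccc3c(c2)[C@@H](c2cc(OC)cc4c2[C@H](c2cc(OC)cc(OC)c2)[C@H](c2ccc(OC)cc2)O4)[C@H](c2ccc(OC)cc2)O3)c1
F2 | step 10 | 4-methoxybenzoate ester of the phenol of F1 | COc1ccc(C(=O)Oc2cc(OC)cc(/C=C/c3ccc4c(c3)[C@@H](c3cc(OC)cc5c3[C@H](c3cc(OC)cc(OC)c3)[C@H](c3ccc(OC)cc3)O5)[C@H](c3ccc(OC)cc3)O4)c2C(=O)c2cc(OC)cc(OC)c2)cc1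
F3 | step 3 | hydrazone of (2-bromo-6-hydroxy-4-methoxyphenyl)(3,5-dimethoxyphenyl)methanone | COc1cc(O)c(C(=NN)c2cc(OC)cc(OC)c2)c(Br)c1
F4 | step 11 | epimer of the target with ring C cis-(2R,3S) | Oc1ccc(-c2oc3cc(O)cc(/C=C/c4ccc5c(c4)[C@@H](c4cc(O)cc6c4[C@H](c4cc(O)cc(O)c4)[C@H](c4ccc(O)cc4)O6)[C@H](c4ccc(O)cc4)O5)c3c2-c2cc(O)cc(O)c2)cc1
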